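The route rests on closing ring C last, by joining the ring-C methylene C9 to the methyl-bearing quaternary cyclobutane carbon C10 (bourbonane numbering, defined below). A diazomethyl ketone on the butenolide carbon C7 gives a rhodium carbenoid at C9 that inserts into the tertiary cyclobutane C10–H bond lying 1,5 to it on the concave α face. This single operation forms the cyclopentenone ring, the quaternary centre (with retention) and the strained cis-syn-cis 5-4-5 array of rings A, B (cyclobutane) and C. The precursor is a spiro-butenolide on a bicyclo[3.2.0]heptane (rings A and B), built from an enone–ketene acetal [2+2] photocycloaddition and convex-face methylation and dihydroxylation.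

Key step: step 16

Numbering and faces: ring B (cyclobutane) = C1, C5, C6, C10; ring A = C1–C5 (C2 acetoxy carbon, C4 carbinol carbon with methyl C15); ring C = C6–C10 (C8 tiglate carbon, C9 methylene, C10 with methyl C14); lactone = O–C6, C7=C11, C12 (C=O), C13 (acetoxymethyl). β is the cyclobutane face that carries H1, H5, C14 and the C6 oxygen; C2, C4, C7 and C9 leave the cyclobutane on the α side. In the target the oxygens at C2, C4, C6 and C8 are all β and C15 is α.

Assumption: hydride is taken to add to the C2 and C8 ketones from the convex β face, so both carbinols are then inverted by Mitsunobu esterification.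

Step 1
Reactants: 1 (R)-linalool
Product: 2 (R)-1-methylcyclopent-2-en-1-ol
Conditions: second-generation Grubbs catalyst RuCl2(=CHPh)(PCy3)(SIMes) (1 mol%), CH2Cl2, 40 °C
Reagents that add atoms: none
Why: Ring-closing metathesis between the vinyl group and the trisubstituted alkene expels 2-methylpropene and leaves the tertiary carbinol stereocentre (later C4) untouched.

Step 2
Reactants: 2 (R)-1-methylcyclopent-2-en-1-ol
Product: 3 (R)-1-methylcyclopent-2-en-1-yl tert-butyldimethylsilyl ether
Conditions: TBSOTf, 2,6-lutidine, CH2Cl2, −78 → 0 °C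
Reagents that add atoms: tert-butyldimethylsilyl triflate, CC(C)(C)[Si](C)(C)OS(=O)(=O)C(F)(F)F
Why: Silylation of the tertiary allylic alcohol with a silyl triflate under amine buffering gives the bulky ether that later controls facial selectivity.

Step 3
Reactants: 3 (R)-1-methylcyclopent-2-en-1-yl tert-butyldimethylsilyl ether
Product: 4 (R)-4-(tert-butyldimethylsilyloxy)-4-methylcyclopent-2-en-1-one
Conditions: Rh2(cap)4 (dirhodium tetracaprolactamate, 1 mol%), tBuOOH (70% in water), K2CO3, CH2Cl2, 23 °C
Reagents that add atoms: tert-butyl hydroperoxide, CC(C)(C)OO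
Why: Catalytic allylic C–H oxidation can only attack the single allylic methylene (the other allylic carbon is quaternary) and should give the 4,4-disubstituted cyclopentenone.

Step 4
Reactants: 4 (R)-4-(tert-butyldimethylsilyloxy)-4-methylcyclopent-2-en-1-one; 5 1,1-diethoxyethene
Product: 6 6,6-diethoxy ketal ketone (rings A and B)
Conditions: hν (350 nm, Pyrex), 5 (8 equiv), CH2Cl2, −40 °C
Reagents that add atoms: none
Why: Enone–alkene [2+2] photocycloaddition through the enone triplet should join the acetal carbon C6 to the β-carbon C5 (head-to-tail), give the cis ring fusion, and occur anti to the large silyloxy group (syn to C15), which sets C1 and C5.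

Step 5
Reactants: 6 6,6-diethoxy ketal ketone
Product: 8 2α-hydroxy cyclobutanone, via 2α-hydroxy diethyl ketal 7 (not isolated)
Conditions: NaBH4, MeOH, −20 °C; then 1 M HCl, THF, 23 °C
Reagents that add atoms: water, O
Why: Borohydride reduction should deliver hydride to the C2 ketone from the convex β face (anti to the cyclobutane bond at C1) to set the 2α alcohol, and aqueous acid then hydrolyses the ketal to the C6 cyclobutanone.

Step 6
Reactants: 8 2α-hydroxy cyclobutanone
Product: 9 2β-acetoxy cyclobutanone
Conditions: AcOH, PPh3, DIAD, THF, 0 → 23 °C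
Reagents that add atoms: acetic acid, CC(=O)O
Why: Mitsunobu esterification displaces the oxyphosphonium by SN2 with inversion, turning the 2α alcohol into the required 2β acetate.

Step 7
Reactants: 9 2β-acetoxy cyclobutanone
Product: 10 10β-methyl cyclobutanone
Conditions: LiN(SiMe3)2 (1.0 equiv), THF, −78 °C; MeI, −78 → −40 °C
Reagents that add atoms: iodomethane, CI
Why: Kinetic enolisation takes place at the C10 methylene (the bridgehead C5 enolate is strained, the acetate is far less acidic) and enolate alkylation on the convex β face places the methyl β and leaves the C10 hydrogen α.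

Step 8
Reactants: 10 10β-methyl cyclobutanone; 11 tert-butyl (triphenylphosphoranylidene)acetate
Product: 12 tert-butyl cyclobutylideneacetate (C6=C7)
Conditions: PhMe, 110 °C
Reagents that add atoms: none
Why: Wittig olefination of the strained, reactive cyclobutanone with a stabilised ylide runs under neutral conditions that should not epimerise C10, and the alkene geometry is irrelevant because C7 is oxidised later.

Step 9
Reactants: 12 tert-butyl cyclobutylideneacetate
Product: 13 6β,7-diol tert-butyl ester
Conditions: K2OsO4·2H2O (cat.), NMO, citric acid, tBuOH/H2O, 23 → 40 °C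
Reagents that add atoms: N-methylmorpholine N-oxide, C[N+]1([O-])CCOCC1; water, O
Why: Upjohn syn-dihydroxylation should take place on the convex β face, the α face being screened by ring A and C15, which sets C6 with its oxygen β and C7 α.

Step 10
Reactants: 13 6β,7-diol tert-butyl ester
Product: 14 6β-hydroxy α-keto tert-butyl ester
Conditions: Dess–Martin periodinane, NaHCO3, CH2Cl2, 0 → 23 °C
Reagents that add atoms: none
Why: Dess–Martin oxidation converts the secondary α-hydroxy ester into the α-keto ester under buffered, non-basic conditions and cannot touch the tertiary C6 hydroxyl.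

Step 11
Reactants: 14 6β-hydroxy α-keto tert-butyl ester; 15 2-(diethoxyphosphoryl)propanoic acid
Product: 17 spiro-butenolide tert-butyl ester (C13 methyl), via keto phosphonate ester 16 (not isolated)
Conditions: DCC, DMAP (cat.), CH2Cl2, 0 → 23 °C; then LiCl, DBU, MeCN, 0 → 23 °C
Reagents that add atoms: none
Why: Steglich esterification of the tertiary alcohol followed by intramolecular Horner–Wadsworth–Emmons olefination of the highly electrophilic α-keto ester closes the five-membered butenolide with the tetrasubstituted C7=C11 bond.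

Step 12
Reactants: 17 spiro-butenolide tert-butyl ester (C13 methyl)
Product: 18 C13 bromide
Conditions: NBS, AIBN (cat.), PhCF3, 80 °C
Reagents that add atoms: N-bromosuccinimide, O=C1CCC(=O)N1Br
Why: Wohl–Ziegler radical bromination attacks the only allylic C–H position, the C13 methyl on the butenolide.

Step 13
Reactants: 18 C13 bromide
Product: 19 C13 acetate
Conditions: KOAc, 18-crown-6 (cat.), MeCN, 23 °C
Reagents that add atoms: potassium acetate, CC(=O)[O-].[K+]
Why: SN2 displacement of the primary allylic bromide by acetate installs the acetoxymethyl group.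

Step 14
Reactants: 19 C13 acetate
Product: 20 C8 carboxylic acid
Conditions: 85% aq. H3PO4, PhMe, 23 → 40 °C
Reagents that add atoms: none
Why: Mild acidolysis removes the tert-butyl group as 2-methylpropene and should spare the tertiary silyl ether, the acetates and the lactone.

Step 15
Reactants: 20 C8 carboxylic acid
Product: 22 diazomethyl ketone, via acid chloride 21 (not isolated)
Conditions: (COCl)2, DMF (cat.), CH2Cl2, 0 °C; then CH2N2 (excess), Et2O, 0 °C
Reagents that add atoms: diazomethane, C=[N+]=[N-]; oxalyl chloride, O=C(Cl)C(=O)Cl (chlorine of 21 only)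
Why: Acylation of diazomethane by the acid chloride (the first stage of an Arndt–Eistert sequence) gives the diazoketone, a second equivalent of diazomethane taking up the HCl.

Step 16
Reactants: 22 diazomethyl ketone
Product: 23 tetracyclic 8-ketone
Conditions: Rh2(OAc)4 (2 mol%), CH2Cl2, 40 °C, slow addition of 22
Reagents that add atoms: none
Why: Rh2(OAc)4 decomposes the diazoketone to an electrophilic divalent rhodium carbenoid at C9 (loss of N2), which inserts into the tertiary C10–H bond through a concerted, asynchronous three-centre transition state with hydride-transfer character. The closest known reaction type is the rhodium-catalysed intramolecular 1,5 C–H insertion of diazomethyl ketones, α,β-unsaturated ones included, which gives cyclopentanones and cyclopentenones. Ring C is closed as a five-membered ring in the 1,5-insertion mode along C9–C8–C7–C6–C10, the spiro-butenolide holding the acyl group in its plane so that C9 can swing under the cyclobutane. The new quaternary stereocentre C10 forms with retention, C9 taking the place of the α hydrogen, so C14 stays β and ring C is cis-fused to the cyclobutane and syn to ring A; this is dictated by the C6 configuration (C7 α, step 9) and the α hydrogen at C10 (step 7). The step needs site selectivity for C10–H over the C13 methylene and over ylide formation: the C13–H bonds are secondary and deactivated by the acetoxy group, H1 and H5 lie on the β face out of reach, and lactone and ester oxygens are poor ylide donors.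

Step 17
Reactants: 23 tetracyclic 8-ketone
Product: 24 8α-alcohol
Conditions: NaBH4, CeCl3·7H2O, MeOH, −78 °C
Reagents that add atoms: none
Why: Luche 1,2-reduction should deliver hydride to the C8 ketone from the convex β face, away from ring A and C15, giving the 8α allylic alcohol without touching the lactone or acetates.

Step 18
Reactants: 24 8α-alcohol; 25 tiglic acid
Product: 26 8β-tiglate silyl ether
Conditions: PPh3, DIAD, PhMe, 0 → 23 °C
Reagents that add atoms: none
Why: Mitsunobu esterification inverts the allylic C8 centre by SN2 attack of tiglate from the open β face and so sets the last stereocentre.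

Step 19
Reactants: 26 8β-tiglate silyl ether
Product: 27 CNP0210373.1
Conditions: HF·pyridine, THF, 0 → 23 °C
Reagents that add atoms: none
Why: Fluoride-assisted cleavage of the tertiary silyl ether under buffered acidic conditions should leave the tiglate, both acetates and the butenolide intact.

Compound list
1 | (R)-linalool, (3R)-3,7-dimethylocta-1,6-dien-3-ol | C=C[C@](C)(O)CCC=C(C)C | starting material
2 | (R)-1-methylcyclopent-2-en-1-ol | C1=C[C@](C)(O)CC1 | intermediate
3 | (R)-1-methylcyclopent-2-en-1-yl tert-butyldimethylsilyl ether | C1=C[C@](C)(O[Si](C)(C)C(C)(C)C)CC1 | intermediate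
4 | (R)-4-(tert-butyldimethylsilyloxy)-4-methylcyclopent-2-en-1-one | O=C1C=C[C@](C)(O[Si](C)(C)C(C)(C)C)C1 | intermediate
5 | 1,1-diethoxyethene (ketene diethyl acetal) | C=C(OCC)OCC | starting material
6 | ketal ketone: cis-fused bicyclo[3.2.0]heptane of ring A and the cyclobutane; C2 ketone, 4β-silyloxy, 4α-methyl, 6,6-diethoxy, C10 methylene, H1 and H5 β | C1[C@@H]2C(=O)C[C@@](C)(O[Si](C)(C)C(C)(C)C)[C@@H]2C1(OCC)OCC | intermediate
7 | 2α-alcohol of 6 (6,6-diethoxy ketal kept) | C1[C@@H]2[C@H](O)C[C@@](C)(O[Si](C)(C)C(C)(C)C)[C@@H]2C1(OCC)OCC | intermediate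
8 | 2α-hydroxy-4β-silyloxy-4α-methyl bicyclic C6 cyclobutanone | C1[C@@H]2[C@H](O)C[C@@](C)(O[Si](C)(C)C(C)(C)C)[C@@H]2C1=O | intermediate
9 | 2β-acetoxy-4β-silyloxy-4α-methyl bicyclic C6 cyclobutanone | C1[C@@H]2[C@@H](OC(C)=O)C[C@@](C)(O[Si](C)(C)C(C)(C)C)[C@@H]2C1=O | intermediate
10 | 2β-acetoxy-10β-methyl (10α-H) bicyclic C6 cyclobutanone | C[C@H]1[C@@H]2[C@@H](OC(C)=O)C[C@@](C)(O[Si](C)(C)C(C)(C)C)[C@@H]2C1=O | intermediate
11 | tert-butyl (triphenylphosphoranylidene)acetate | CC(C)(C)OC(=O)C=P(c1ccccc1)(c1ccccc1)c1ccccc1 | starting material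
12 | tert-butyl ester of the C6=C7 alkylidene acetate of 10 (E/Z mixture, not specified) | C[C@H]1[C@@H]2[C@@H](OC(C)=O)C[C@@](C)(O[Si](C)(C)C(C)(C)C)[C@@H]2C1=CC(=O)OC(C)(C)C | intermediate
13 | 6β-hydroxy diol ester: C6 carries β-OH and, on the α side, C7H(OH)CO2tBu (C7 epimers, not specified) | C[C@H]1[C@@H]2[C@@H](OC(C)=O)C[C@@](C)(O[Si](C)(C)C(C)(C)C)[C@@H]2[C@]1(O)C(O)C(=O)OC(C)(C)C | intermediate
14 | 6β-hydroxy α-keto tert-butyl ester (C7 ketone) | C[C@H]1[C@@H]2[C@@H](OC(C)=O)C[C@@](C)(O[Si](C)(C)C(C)(C)C)[C@@H]2[C@]1(O)C(=O)C(=O)OC(C)(C)C | intermediate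
15 | 2-(diethoxyphosphoryl)propanoic acid | CCOP(=O)(OCC)C(C)C(=O)O | starting material
16 | 6β-O-[2-(diethoxyphosphoryl)propanoyl] α-keto tert-butyl ester (phosphonate carbon not specified) | C[C@H]1[C@@H]2[C@@H](OC(C)=O)C[C@@](C)(O[Si](C)(C)C(C)(C)C)[C@@H]2[C@]1(OC(=O)C(C)P(=O)(OCC)OCC)C(=O)C(=O)OC(C)(C)C | intermediate
17 | spiro-butenolide at C6 (O6 β, C7 α): C11 methyl (C13), C7 tert-butoxycarbonyl (C8) | C[C@H]1[C@@H]2[C@@H](OC(C)=O)C[C@@](C)(O[Si](C)(C)C(C)(C)C)[C@@H]2[C@@]13OC(=O)C(C)=C3C(=O)OC(C)(C)C | intermediate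
18 | spiro-butenolide with C13 bromomethyl | C[C@H]1[C@@H]2[C@@H](OC(C)=O)C[C@@](C)(O[Si](C)(C)C(C)(C)C)[C@@H]2[C@@]13OC(=O)C(CBr)=C3C(=O)OC(C)(C)C | intermediate
19 | spiro-butenolide with C13 acetoxymethyl, tert-butyl ester at C8 | C[C@H]1[C@@H]2[C@@H](OC(C)=O)C[C@@](C)(O[Si](C)(C)C(C)(C)C)[C@@H]2[C@@]13OC(=O)C(COC(C)=O)=C3C(=O)OC(C)(C)C | intermediate
20 | spiro-butenolide C8 carboxylic acid | C[C@H]1[C@@H]2[C@@H](OC(C)=O)C[C@@](C)(O[Si](C)(C)C(C)(C)C)[C@@H]2[C@@]13OC(=O)C(COC(C)=O)=C3C(=O)O | intermediate
21 | spiro-butenolide C8 acid chloride | C[C@H]1[C@@H]2[C@@H](OC(C)=O)C[C@@](C)(O[Si](C)(C)C(C)(C)C)[C@@H]2[C@@]13OC(=O)C(COC(C)=O)=C3C(=O)Cl | intermediate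
22 | spiro-butenolide diazomethyl ketone, C8(=O)–C9H=N2 on C7 | C[C@H]1[C@@H]2[C@@H](OC(C)=O)C[C@@](C)(O[Si](C)(C)C(C)(C)C)[C@@H]2[C@@]13OC(=O)C(COC(C)=O)=C3C(=O)C=[N+]=[N-] | intermediate
23 | tetracyclic 8-ketone: cis-syn-cis 5-4-5 core with fused butenolide, 2β-OAc, 4β-silyloxy, 13-OAc | O=C1C[C@]2(C)[C@@H]3[C@@H](OC(C)=O)C[C@@](C)(O[Si](C)(C)C(C)(C)C)[C@@H]3[C@@]23OC(=O)C(COC(C)=O)=C13 | intermediate
24 | tetracyclic 8α-alcohol | O[C@@H]1C[C@]2(C)[C@@H]3[C@@H](OC(C)=O)C[C@@](C)(O[Si](C)(C)C(C)(C)C)[C@@H]3[C@@]23OC(=O)C(COC(C)=O)=C13 | intermediate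
25 | tiglic acid, (E)-2-methylbut-2-enoic acid | C/C=C(\C)C(=O)O | starting material
26 | 8β-tiglate, 4β-silyl ether of the target | C/C=C(\C)C(=O)O[C@H]1C[C@]2(C)[C@@H]3[C@@H](OC(C)=O)C[C@@](C)(O[Si](C)(C)C(C)(C)C)[C@@H]3[C@@]23OC(=O)C(COC(C)=O)=C13 | intermediate
27 | CNP0210373.1 | C/C=C(\C)C(=O)O[C@H]1C[C@]2(C)[C@@H]3[C@@H](OC(C)=O)C[C@@](C)(O)[C@@H]3[C@@]23OC(=O)C(COC(C)=O)=C13 | target

Total step count: 19. Longest linear sequence: 19 steps, from (R)-linalool 1 (compounds 5, 11, 15 and 25 are purchased).

Steps most likely to fail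

Step 16 (key step). The carbenoid may lose site selectivity: it may insert into the C13 methylene C–H bonds or be trapped as a carbonyl ylide by the C13 acetate instead of reaching C10–H. Fallback: the ring closure is moved ahead of the C13 oxidation, so that only a methyl group flanks the carbenoid on that side. It sets out from butenolide 17. Acidolysis (85% aq. H3PO4, PhMe) gives the C13-methyl acid F1, oxalyl chloride the C13-methyl acid chloride F2 and diazomethane the C13-methyl diazoketone F3. Rh2(OAc)4 then closes ring C to the C13-methyl tetracyclic ketone F4. Wohl–Ziegler bromination (NBS, AIBN) gives the C13 bromide F5, and potassium acetate brings the route back at ketone 23.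

Step 11. Before the hindered tertiary hydroxyl of 14 is acylated, the 1-acylcyclobutanol may undergo α-ketol ring expansion (migration of C5 or C10 to the keto carbon). Fallback: acylation is placed before oxidation, so that no free α-ketol is ever present. It sets out from diol 13. Selective silylation of the secondary hydroxyl (Et3SiCl, imidazole) gives the C7 triethylsilyl ether F6. Steglich acylation of the tertiary hydroxyl with 15 gives the silylated phosphonate ester F7, and HF·pyridine the C7 alcohol F8. Dess–Martin oxidation then gives keto phosphonate 16, where the route is rejoined (LiCl, DBU to 17).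

Step 18. The allylic oxyphosphonium on the concave face may undergo E2 elimination toward the cross-conjugated dienolide, or the crowded hydroxyl may not be activated at all. Fallback: inversion is avoided by setting C8 under reagent control. It sets out from ketone 23. Corey–Bakshi–Shibata reduction ((R)-2-methyl-CBS-oxazaborolidine, catecholborane, −78 °C, with the alkenyl carbon C7 as the large group) should give the 8β-alcohol F9. Steglich esterification with tiglic acid 25 (DCC, DMAP), which retains configuration, returns the route at tiglate 26.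

Further compounds
F1 | step 16 | C13-methyl spiro-butenolide C8 acid | C[C@H]1[C@@H]2[C@@H](OC(C)=O)C[C@@](C)(O[Si](C)(C)C(C)(C)C)[C@@H]2[C@@]13OC(=O)C(C)=C3C(=O)O
F2 | step 16 | C13-methyl spiro-butenolide C8 acid chloride | C[C@H]1[C@@H]2[C@@H](OC(C)=O)C[C@@](C)(O[Si](C)(C)C(C)(C)C)[C@@H]2[C@@]13OC(=O)C(C)=C3C(=O)Cl
F3 | step 16 | C13-methyl diazomethyl ketone | C[C@H]1[C@@H]2[C@@H](OC(C)=O)C[C@@](C)(O[Si](C)(C)C(C)(C)C)[C@@H]2[C@@]13OC(=O)C(C)=C3C(=O)C=[N+]=[N-]
F4 | step 16 | C13-methyl tetracyclic 8-ketone | O=C1C[C@]2(C)[C@@H]3[C@@H](OC(C)=O)C[C@@](C)(O[Si](C)(C)C(C)(C)C)[C@@H]3[C@@]23OC(=O)C(C)=C13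
F5 | step 16 | C13-bromomethyl tetracyclic 8-ketone | O=C1C[C@]2(C)[C@@H]3[C@@H](OC(C)=O)C[C@@](C)(O[Si](C)(C)C(C)(C)C)[C@@H]3[C@@]23OC(=O)C(CBr)=C13
F6 | step 11 | 6β-hydroxy C7 triethylsilyl ether tert-butyl ester | C[C@H]1[C@@H]2[C@@H](OC(C)=O)C[C@@](C)(O[Si](C)(C)C(C)(C)C)[C@@H]2[C@]1(O)C(O[Si](CC)(CC)CC)C(=O)OC(C)(C)C
F7 | step 11 | 6β-O-phosphonopropanoyl C7 triethylsilyl ether | C[C@H]1[C@@H]2[C@@H](OC(C)=O)C[C@@](C)(O[Si](C)(C)C(C)(C)C)[C@@H]2[C@]1(OC(=O)C(C)P(=O)(OCC)OCC)C(O[Si](CC)(CC)CC)C(=O)OC(C)(C)C
F8 | step 11 | 6β-O-phosphonopropanoyl C7 alcohol | C[C@H]1[C@@H]2[C@@H](OC(C)=O)C[C@@](C)(O[Si](C)(C)C(C)(C)C)[C@@H]2[C@]1(OC(=O)C(C)P(=O)(OCC)OCC)C(O)C(=O)OC(C)(C)C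
F9 | step 18 | tetracyclic 8β-alcohol | O[C@H]1C[C@]2(C)[C@@H]3[C@@H](OC(C)=O)C[C@@](C)(O[Si](C)(C)C(C)(C)C)[C@@H]3[C@@]23OC(=O)C(COC(C)=O)=C13
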